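The benzene ring is cut at C1–C2 and C3–C4, which removes the unsubstituted C2–C3 edge as a two-carbon acetylene unit. The ester C–O bond is cut next, and the C16–C17 bond of the C40 acid last.
The ring is 1,4-disubstituted, so C1 (side chain), C6, C5, C4 (hydroxyl) and the phenol oxygen correspond to C2, C3, C4, C5 and O1 of a 2-substituted furan. The para carbons C1 and C4 are the two furan carbons that flank the oxygen and serve as diene termini.
For the chain, a C24 Grignard reagent is joined to a C16 ω-bromo acid (Li2CuCl4). The acid becomes its chloride and esterifies 2-(furan-2-yl)ethanol while the molecule holds a single hydroxyl.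
Acetylene itself is too poor a dienophile for a furan and offers a Lewis acid nothing to bind, so the two-carbon unit enters as (E)-1,2-bis(phenylsulfonyl)ethylene. The Diels–Alder addition closes the only new ring, Na(Hg) strips both sulfonyl groups to give the 7-oxanorbornadiene, and BF3·OEt2 opens the oxygen bridge to the phenol.
The target has no stereocentre, and the four centres made in the cycloaddition are erased in the last two steps.

Key step: step 5

Assumption: the acyl group is read as the unbranched C40 chain (39 carbons plus the carbonyl carbon), and all four starting materials are taken as catalogue items.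

Step 1
Reactants: 1 1-bromotetracosane
Product: 2 tetracosylmagnesium bromide (kept as a warm THF solution)
Conditions: Mg turnings (1.3 equiv), iodine (one crystal), THF, 55 °C
Reagents that add atoms: magnesium, [Mg]
Why: Grignard formation by insertion of magnesium into a primary C–Br bond is routine, warm THF keeps the waxy bromide and the reagent dissolved, and slow addition holds Wurtz coupling down.

Step 2
Reactants: 2 tetracosylmagnesium bromide; 3 16-bromohexadecanoic acid
Product: 6 tetracontanoic acid, via chloromagnesium 16-bromohexadecanoate 4 (not isolated), via chloromagnesium tetracontanoate 5 (not isolated)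
Conditions: 3, MeMgCl (1.0 equiv), THF, −20 °C; then Li2CuCl4 (3 mol %), NMP (4 equiv), 2 (1.3 equiv, added warm), 0 → 25 °C; 1 M HCl
Reagents that add atoms: none
Why: Copper-catalysed cross-coupling of a primary alkyl Grignard reagent with a primary alkyl bromide (Kochi–Schlosser type) is the standard route to very long fatty acids, and the carboxyl group is shielded in the flask as its magnesium salt, which the organocopper species does not attack at these temperatures.

Step 3
Reactants: 6 tetracontanoic acid
Product: 7 tetracontanoyl chloride
Conditions: SOCl2 (3 equiv), toluene, 75 °C; evaporation from toluene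
Reagents that add atoms: thionyl chloride, O=S(Cl)Cl
Why: Acid chloride formation with thionyl chloride runs through the acyl chlorosulfite, gives only gaseous by-products and suits an acid that dissolves only in warm toluene.

Step 4
Reactants: 7 tetracontanoyl chloride; 8 2-(furan-2-yl)ethanol
Product: 9 2-(furan-2-yl)ethyl tetracontanoate
Conditions: pyridine (2 equiv), DMAP (5 mol %), toluene, 50 °C
Reagents that add atoms: none
Why: DMAP-catalysed acylation of a primary alcohol by an acid chloride (nucleophilic acyl substitution) is fast, and pyridine binds the HCl that would otherwise attack the acid-sensitive furan.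

Step 5
Reactants: 9 2-(furan-2-yl)ethyl tetracontanoate; 10 (E)-1,2-bis(phenylsulfonyl)ethylene
Product: 11 2-[5,6-trans-bis(phenylsulfonyl)-7-oxabicyclo[2.2.1]hept-2-en-1-yl]ethyl tetracontanoate (racemic mixture of the two trans diastereomers)
Conditions: 10 (1.2 equiv), ClCH2CH2Cl (about 1 M), 60 °C, sealed vessel
Reagents that add atoms: none
Why: The step is a concerted, suprafacial, normal-electron-demand [4+2] cycloaddition in which the alkyl-raised HOMO of the furan meets the LUMO of the doubly sulfonyl-activated alkene, so furan C2 and C5 each bond to one alkene carbon and the future arene bonds C1–C2 and C3–C4 form together. The closest known reaction type is the Diels–Alder addition of furans to 1,2-bis(arylsulfonyl)ethylenes used as acetylene equivalents; acetylene itself is avoided because its LUMO is high and it has no site at which a Lewis acid could lower it. The six-membered carbocycle closes by intermolecular [4+2] cycloaddition, both ring bonds at once, and the furan oxygen is left as the one-atom bridge of a 7-oxabicyclo[2.2.1]hept-2-ene. Four stereocentres arise: C1 and C4 are tied to each other by addition to one face of the planar diene, C5 and C6 stay trans because the E geometry of 10 is retained, and which sulfonyl group lies endo is not controlled, so two racemic diastereomers are expected whose centres all vanish in steps 6 and 7. There is no regiochemical question because the two carbons of 10 are equivalent, the ester is inert, and the only demand is thermodynamic: high concentration and a temperature no higher than solubility requires should hold the reversible addition on the adduct side.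

Step 6
Reactants: 11 2-[5,6-trans-bis(phenylsulfonyl)-7-oxabicyclo[2.2.1]hept-2-en-1-yl]ethyl tetracontanoate
Product: 12 2-(7-oxabicyclo[2.2.1]hepta-2,5-dien-1-yl)ethyl tetracontanoate
Conditions: 6 % Na(Hg) (6 equiv Na), NaH2PO4 (8 equiv), THF–MeOH 5:1, 0 → 20 °C; short pad of basic alumina
Reagents that add atoms: none
Why: Two electron transfers cleave one C–S bond and the β-sulfonyl carbanion expels benzenesulfinate (reductive 1,2-elimination of a vicinal disulfone, the Julia-type unmasking established for this class of acetylene equivalent), while the phosphate buffer keeps methoxide too low to attack the ester.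

Step 7
Reactants: 12 2-(7-oxabicyclo[2.2.1]hepta-2,5-dien-1-yl)ethyl tetracontanoate
Product: 13 2-(4-hydroxyphenyl)ethyl tetracontanoate
Conditions: BF3·OEt2 (10 mol %), toluene, 30 °C; aq NaHCO3; recrystallisation from ethyl acetate–heptane
Reagents that add atoms: none
Why: In this acid-catalysed isomerisation of a 7-oxanorbornadiene to a phenol, BF3 binds the bridge oxygen, only the C1–O bond at the alkyl-bearing bridgehead ionises because it alone gives a tertiary, doubly allylic arenium ion, and loss of the C4 proton aromatises the ring with the former furan oxygen para to the side chain.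

Compound list
1 | 1-bromotetracosane | CCCCCCCCCCCCCCCCCCCCCCCCBr | starting material
2 | tetracosylmagnesium bromide | CCCCCCCCCCCCCCCCCCCCCCCC[Mg]Br | intermediate
3 | 16-bromohexadecanoic acid | OC(=O)CCCCCCCCCCCCCCCBr | starting material
4 | chloromagnesium 16-bromohexadecanoate | Cl[Mg]OC(=O)CCCCCCCCCCCCCCCBr | intermediate
5 | chloromagnesium tetracontanoate | CCCCCCCCCCCCCCCCCCCCCCCCCCCCCCCCCCCCCCCC(=O)O[Mg]Cl | intermediate
6 | tetracontanoic acid | CCCCCCCCCCCCCCCCCCCCCCCCCCCCCCCCCCCCCCCC(=O)O | intermediate
7 | tetracontanoyl chloride | CCCCCCCCCCCCCCCCCCCCCCCCCCCCCCCCCCCCCCCC(=O)Cl | intermediate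
8 | 2-(furan-2-yl)ethanol | OCCc1ccco1 | starting material
9 | 2-(furan-2-yl)ethyl tetracontanoate | CCCCCCCCCCCCCCCCCCCCCCCCCCCCCCCCCCCCCCCC(=O)OCCc1ccco1 | intermediate
10 | (E)-1,2-bis(phenylsulfonyl)ethylene | O=S(=O)(/C=C/S(=O)(=O)c1ccccc1)c1ccccc1 | starting material
11 | 2-[5,6-trans-bis(phenylsulfonyl)-7-oxabicyclo[2.2.1]hept-2-en-1-yl]ethyl tetracontanoate (racemic; 5-endo,6-exo isomer drawn, the 5-exo,6-endo isomer is expected beside it) | CCCCCCCCCCCCCCCCCCCCCCCCCCCCCCCCCCCCCCCC(=O)OCC[C@@]12C=C[C@@H](O1)[C@H](S(=O)(=O)c1ccccc1)[C@H]2S(=O)(=O)c1ccccc1 | intermediate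
12 | 2-(7-oxabicyclo[2.2.1]hepta-2,5-dien-1-yl)ethyl tetracontanoate (achiral) | CCCCCCCCCCCCCCCCCCCCCCCCCCCCCCCCCCCCCCCC(=O)OCCC12C=CC(O1)C=C2 | intermediate
13 | 2-(4-hydroxyphenyl)ethyl tetracontanoate | CCCCCCCCCCCCCCCCCCCCCCCCCCCCCCCCCCCCCCCC(=O)OCCc1ccc(O)cc1 | target

Total step count: 7. Longest linear sequence: 7 steps (1 → 2 → 6 → 7 → 9 → 11 → 12 → 13).

The three steps most likely to fail are steps 5, 6 and 2.

**First risk, step 5.** The cycloaddition is reversible and both partners are sparingly soluble. The addition may therefore stall short of completion, or revert at the temperature needed to keep the wax dissolved. The fallback exchanges the order of acylation and cycloaddition.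
- It sets out from 8, a mobile liquid that can be used in excess with 10 in CH2Cl2 at 25 °C, where the equilibrium lies further on the adduct side.
- This should give 2-[5,6-trans-bis(phenylsulfonyl)-7-oxabicyclo[2.2.1]hept-2-en-1-yl]ethanol F1.
- F1 is then acylated with 7 (pyridine, CH2Cl2–toluene, 30 °C). No stronger base is used, to spare the acidic α-sulfonyl hydrogens.
- The sequence comes back to the route at 11.

**Second risk, step 6.** After the first C–S cleavage the carbanion may expel the oxygen bridge in place of the second sulfinate. Methoxide formed at the amalgam surface may also cleave the ester. The fallback gives up ring construction and acylates a preformed, phenol-protected arene.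
- It sets out from 7, which acylates commercial 2-[4-(benzyloxy)phenyl]ethanol (pyridine, DMAP, toluene, 50 °C) to give 2-[4-(benzyloxy)phenyl]ethyl tetracontanoate F2.
- Hydrogenolysis (H2, Pd/C, THF–EtOAc, 40 °C) removes the benzyl group.
- The sequence comes back to the route at 13.

**Third risk, step 2.** The waxy Grignard reagent may precipitate. Homocoupling or β-hydride loss at copper may then consume it faster than the slow sp3–sp3 coupling proceeds. The fallback replaces the organomagnesium coupling by alkylation of a sulfone-stabilised carbanion.
- It sets out from 1, which is heated with PhSO2Na in DMF (80 °C) to give phenyl tetracosyl sulfone F3.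
- n-BuLi in THF–DMPU converts F3 into 1-lithiotetracosyl phenyl sulfone F4, and two equivalents of F4 are added to 3.
- The first equivalent deprotonates the acid to lithium 16-bromohexadecanoate F5 and returns F3.
- The second equivalent displaces the bromide, and acidic work-up should give racemic 17-(phenylsulfonyl)tetracontanoic acid F6.
- Reductive desulfonylation (Na(Hg), Na2HPO4, THF–MeOH) comes back to the route at 6.

Further compounds
F1 | step 5 | 2-[5,6-trans-bis(phenylsulfonyl)-7-oxabicyclo[2.2.1]hept-2-en-1-yl]ethanol (racemic; 5-endo,6-exo isomer drawn, the 5-exo,6-endo isomer is expected beside it) | OCC[C@@]12C=C[C@@H](O1)[C@H](S(=O)(=O)c1ccccc1)[C@H]2S(=O)(=O)c1ccccc1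
F2 | step 6 | 2-[4-(benzyloxy)phenyl]ethyl tetracontanoate | CCCCCCCCCCCCCCCCCCCCCCCCCCCCCCCCCCCCCCCC(=O)OCCc1ccc(OCc2ccccc2)cc1
F3 | step 2 | phenyl tetracosyl sulfone | CCCCCCCCCCCCCCCCCCCCCCCCS(=O)(=O)c1ccccc1
F4 | step 2 | 1-lithiotetracosyl phenyl sulfone | CCCCCCCCCCCCCCCCCCCCCCCC([Li])S(=O)(=O)c1ccccc1
F5 | step 2 | lithium 16-bromohexadecanoate | [Li+].[O-]C(=O)CCCCCCCCCCCCCCCBr
F6 | step 2 | 17-(phenylsulfonyl)tetracontanoic acid (racemic) | CCCCCCCCCCCCCCCCCCCCCCCC(S(=O)(=O)c1ccccc1)CCCCCCCCCCCCCCCC(=O)O
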